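**The reading.** At the reading, 4.0 h after the start, one choice has to be made for the next charge: 66.0 mM of partner, or Sunday's 130 mM, which left 11.3 % of the substrate beside 25.0 % of over-reaction product.

| flask | substrate | partner | free catalyst | added ligand | remark | time |
|---|---|---|---|---|---|---|
| Tuesday's | 44 mM | 33 mM | 1.9 mM | 3.3 mM | run made earlier |  |
| Sunday's | 44 mM | 130 mM | 1.9 mM | 3.3 mM | run made earlier |  |
| Wednesday's | 66 mM | 66 mM | 1.9 mM | 3.3 mM | run made earlier |  |
| flask | 44 mM | 66.0 mM | 1.9 mM | 3.3 mM |  | 4.0 h |

- Tuesday's (time / h: over-reaction product / %, substrate / %, target / %): 0.333: 0, 96.3, 3.6; 0.667: 0.3, 91.2, 7.7; 1.50: 1.4, 84.5, 15.1; 4.00: 1.6, 70.5, 26.3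
- Sunday's (time / h: over-reaction product / %, substrate / %, target / %): 0.333: 0, 85.7, 14.2; 0.667: 1.9, 73.4, 23.3; 1.50: 8.4, 53.4, 40.6; 4.00: 25.0, 11.3, 64.2
- Wednesday's (time / h: over-reaction product / %, substrate / %, target / %): 0.500: 0, 90.7, 7.4; 1.33: 2.4, 83.6, 14.3; 2.50: 2.8, 72.8, 24.1; 4.00: 3.5, 62.0, 30.8

(standard deviation of a reading: 1 percentage point)

* the over-reaction product in the flask at 4.0 h, as a percentage of the substrate charged
* the substrate in the flask at 4.0 h, as a percentage of the substrate charged
* the target in the flask at 4.0 h, as a percentage of the substrate charged

- on the list of suspects stand: free catalyst + added ligand <-> idle complex; catalyst intermediate C -> free catalyst + target; partner + free catalyst <-> catalyst intermediate A; partner + target -> over-reaction product; substrate + catalyst intermediate A -> catalyst intermediate B; partner <-> dormant form; catalyst intermediate B -> by-product + catalyst intermediate C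

**Mean turnover.** Wednesday's run had the flask's partner, free catalyst and added ligand charges, and its substrate stood at 62.0 % at the same time. Its curve, replaced by its mean, gives 3.30 /h: this is the mean turnover frequency, the substrate used up to the reading, per hour and per amount of free catalyst charged. Tuesday's run, with half the partner and 44 mM of substrate against 66 mM, gives 1.71 /h, half as much, so the figure moved with the partner across that change of substrate.

**The error.** The mean hides a fall: Wednesday's last stretch ran at 4.75 mM/h, slower than the mean of 6.27 mM/h. The flask is read at the same time, though, so that fall lies inside the figure. The reckoning here gives 25.1 mM used, leaving 43.0 % of the substrate. That leaves 18.9 mM, less than Wednesday's 40.9 mM, a range the figure was not read from. Sunday's run used more substrate, 39.0 mM against the 25.1 mM reckoned here, but 28.2 % of what it used stood as over-reaction product, against 9.21 % in Wednesday's run, which had the flask's partner charge with more substrate. The smaller loss is here put above the larger use, so the next run goes ahead at 66.0 mM.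

**The forecast.** On the ground that “Substrate loss tracks the partner roughly first order”, the forecast gave 44 % of substrate, 47 % of target and 8 % of over-reaction product. The reckoning above stands 1 percentage point lower on substrate.

**The flask.** At 4.0 h the flask holds 45.6 % of substrate, 46.6 % of target and 7.67 % of over-reaction product, each within the forecast's margin.

    free catalyst + added ligand ⇌ idle complex (K = 320 /M, k = 8.60 /M/min)
    catalyst intermediate C → free catalyst + target (k = 110 /min)
    partner + free catalyst ⇌ catalyst intermediate A (K = 40.0 /M, k = 3.20 /M/min)
    partner + target → over-reaction product (k = 0.0380 /M/min)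
    substrate + catalyst intermediate A → catalyst intermediate B (k = 37.0 /M/min)
    partner ⇌ dormant form (K = 0.580, k = 0.0340 /min)
    catalyst intermediate B → by-product + catalyst intermediate C (k = 1.10 /min)

Its own mean turnover comes to 3.15 /h against 3.30 /h. The target moves by 5 points once free catalyst is charged at 1.66 mM or 2.15 mM, all else held. For the neighbour charged with 0.47 mM of free catalyst, 3.30 /h gives 6.20 mM used and 85.9 % of the substrate left; that neighbour holds 84.6 %.

(The earlier runs and the new flask are calculated on assumed constants; the scatter is artificial.)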